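Ring B, the 2,5-dihydrofuran O1–C8–C7=C6–C5 (carotenoid numbering), is made by joining C7 to C8. Lithiated trimethylsilyldiazomethane turns the C6 ketone of an α-alkoxy ketone into an exocyclic alkylidene carbene at C7, which inserts into an O–CH2 bond of the allylic ether on C5: one operation adds C7, closes ring B and sets C8. The step exploits that C6 of ring A lies between the quaternary C1 and C5, leaving the carbene no other outlet, and that the cis 3,5-dioxygenation holds O1 equatorial beside the axial C5 methyl. The precursor is a C14 keto ether; the polyene follows by three Wittig reactions.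

Key step: step 9

Remarks on the chemistry:
- Carotenoid locants are used for the skeleton: ring A is C1–C6 (C1 gem-dimethyl, C3 carbinol, C5 methyl-bearing), ring B is O1, C5, C6, C7, C8, and the chain runs C9–C15, C15'–C8'.
- The target is (3R,5R,8R): the 3-OH is cis to O1 on ring A, and C9 is trans to the C5 methyl on ring B.
- (4R,6R)-4-Hydroxy-2,2,6-trimethylcyclohexanone (actinol), prenol and (2E,4E,6E)-2,7-dimethylocta-2,4,6-trienedial are assumed to be commercial.
- Polyene steps are run under argon with exclusion of light, on silica deactivated with Et3N.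

Step 1
Reactants: 1 (4R,6R)-4-hydroxy-2,2,6-trimethylcyclohexanone
Product: 4 (2R,4S)-2,4-dihydroxy-2,6,6-trimethylcyclohexanone, via bis-silyl enol ether 2 (not isolated), via bis-silyloxy ketone 3 (not isolated)
Conditions: LiN(iPr)2 (2.2 equiv), Me3SiCl, THF, −78 °C; then mCPBA, NaHCO3, hexane/CH2Cl2, −20 °C; then K2CO3 (cat.), MeOH, 0 °C
Reagents that add atoms: mCPBA (OOC(=O)c1cccc(Cl)c1)
Why: Rubottom oxidation: the only possible enolate (C5=C6) is trapped as the silyl enol ether and should be epoxidised anti to the C3 silyloxy group (the usual facial preference of peracids on 3-oxygenated 2,6,6-trimethylcyclohexene rings), so silyl migration and methanolysis give the trans ketol with C5 in the R configuration; the minor cis isomer is removed by chromatography before step 2.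

Step 2
Reactants: 4 (2R,4S)-2,4-dihydroxy-2,6,6-trimethylcyclohexanone
Product: 5 (R)-2-hydroxy-2,6,6-trimethylcyclohexane-1,4-dione
Conditions: Dess–Martin periodinane, NaHCO3, CH2Cl2, 0 °C to rt
Reagents that add atoms: none
Why: Dess–Martin oxidation takes the only secondary alcohol (the tertiary ketol hydroxyl is inert) and deliberately erases the C3 stereocentre after it has relayed its configuration to C5.

Step 3
Reactants: 5 (R)-2-hydroxy-2,6,6-trimethylcyclohexane-1,4-dione
Product: 6 (2R,4R)-2,4-dihydroxy-2,6,6-trimethylcyclohexanone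
Conditions: Et2BOMe, THF/MeOH, −78 °C; then NaBH4, −78 °C; AcOH quench, MeOH co-evaporation
Reagents that add atoms: none
Why: Narasaka–Prasad 1,3-syn reduction: the diethylboron chelate between the C5 oxygen and the unhindered C3 carbonyl holds that oxygen axial, so external hydride enters from the equatorial side (the axial face is closed by the chelate and the axial C1 methyl) and gives the cis diol (new C3 centre R), while the C6 ketone between two quaternary carbons should not react at −78 °C.

Step 4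
Reactants: 6 (2R,4R)-2,4-dihydroxy-2,6,6-trimethylcyclohexanone
Product: 7 (2R,4R)-4-(tert-butyldimethylsilyloxy)-2-hydroxy-2,6,6-trimethylcyclohexanone
Conditions: tBuMe2SiCl, imidazole, DMF, 0 °C to rt
Reagents that add atoms: tert-butyldimethylsilyl chloride (C[Si](C)(Cl)C(C)(C)C)
Why: Silyl ether formation should occur only at the unhindered secondary hydroxyl, the tertiary ketol hydroxyl being too hindered for this reagent.

Step 5
Reactants: 8 3-methylbut-2-en-1-ol (prenol)
Product: 9 tert-butyldimethyl(3-methylbut-2-enyloxy)silane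
Conditions: tBuMe2SiCl, imidazole, CH2Cl2, rt
Reagents that add atoms: tert-butyldimethylsilyl chloride (C[Si](C)(Cl)C(C)(C)C)
Why: Standard silyl ether protection of a primary allylic alcohol.

Step 6
Reactants: 9 tert-butyldimethyl(3-methylbut-2-enyloxy)silane
Product: 10 (E)-4-(tert-butyldimethylsilyloxy)-2-methylbut-2-en-1-ol
Conditions: SeO2 (cat.), tBuOOH, salicylic acid (cat.), CH2Cl2, rt
Reagents that add atoms: tert-butyl hydroperoxide (CC(C)(C)OO), its oxygen relayed by SeO2 (O=[Se]=O)
Why: Allylic oxidation with SeO2 (ene reaction, then 2,3-sigmatropic shift) functionalises the (E)-methyl group of the trisubstituted alkene and so gives the (E)-allylic alcohol.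

Step 7
Reactants: 10 (E)-4-(tert-butyldimethylsilyloxy)-2-methylbut-2-en-1-ol
Product: 11 (E)-(4-bromo-3-methylbut-2-enyloxy)(tert-butyl)dimethylsilane
Conditions: CBr4, PPh3, CH2Cl2, −20 to 0 °C
Reagents that add atoms: carbon tetrabromide (BrC(Br)(Br)Br)
Why: Appel bromination (SN2 on the alkoxyphosphonium ion) converts the primary allylic alcohol into the bromide without allylic transposition at low temperature.

Step 8
Reactants: 7 (2R,4R)-4-(tert-butyldimethylsilyloxy)-2-hydroxy-2,6,6-trimethylcyclohexanone; 11 (E)-(4-bromo-3-methylbut-2-enyloxy)(tert-butyl)dimethylsilane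
Product: 12 (2R,4R)-4-(tert-butyldimethylsilyloxy)-2-[(E)-4-(tert-butyldimethylsilyloxy)-2-methylbut-2-enyloxy]-2,6,6-trimethylcyclohexanone
Conditions: NaH, Bu4NI (cat.), THF/DMF, 0 °C
Reagents that add atoms: none
Why: Williamson etherification: the tertiary alkoxide of the non-enolisable ketol is alkylated by the primary allylic bromide in an SN2 reaction.

Step 9
Reactants: 12 (2R,4R)-4-(tert-butyldimethylsilyloxy)-2-[(E)-4-(tert-butyldimethylsilyloxy)-2-methylbut-2-enyloxy]-2,6,6-trimethylcyclohexanone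
Product: 16 (2R,6R,7aR)-6-(tert-butyldimethylsilyloxy)-2-[(E)-4-(tert-butyldimethylsilyloxy)but-2-en-2-yl]-4,4,7a-trimethyl-2,4,5,6,7,7a-hexahydrobenzofuran, via lithium alkoxide adduct 13 (not isolated), via diazoalkene 14 (not isolated), via alkylidene carbene 15 (not isolated)
Conditions: Me3SiCHN2, n-BuLi, THF, −78 °C; then 12, −78 to 0 °C
Reagents that add atoms: trimethylsilyldiazomethane (C[Si](C)(C)C=[N+]=[N-])
Why: Lithiated trimethylsilyldiazomethane adds to the non-enolisable C6 carbonyl (13), and a 1,3-Brook shift with loss of Me3SiOLi (Peterson-type olefination) gives diazoalkene 14, which loses N2 to the exocyclic alkylidene carbene 15; its empty in-plane p orbital at C7 then inserts into one allylic O–CH2 bond of the ether, which is the alkylidene carbene 1,5 C–H insertion known to convert α-alkoxy ketones into 2,5-dihydrofurans. Ring B closes through a five-centre in-plane (σ-type) insertion with retention at carbon, a geometry that a π-nucleophile could not reach in this 5-endo arrangement. No other outlet exists: C1 and C5 are quaternary, every other C–H bond is 1,4 or would need a bridgehead alkene, and a 1,2-shift would give a cycloheptyne. The new stereocentre C8 is controlled by ring A: with O1 and the C3 silyloxy group both equatorial, the C5–O1 bond eclipses C6=C7 and the C5 methyl is axial, so the C9 substituent should take the pseudo-equatorial site of the half-chair transition state, anti to that methyl (8R). The step needs selection between the two diastereotopic C8–H bonds, secured by this axial methyl, and chemoselectivity against cyclopropanation of C9=C10, secured by the activation of the allylic α-oxy C–H bond.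

Step 10
Reactants: 16 bis-silyl ether of the C15 dihydrofuran
Product: 17 (2R,6R,7aR)-2-[(E)-4-hydroxybut-2-en-2-yl]-4,4,7a-trimethyl-2,4,5,6,7,7a-hexahydrobenzofuran-6-ol
Conditions: Bu4NF, THF, 0 °C to rt
Reagents that add atoms: none
Why: Fluoride-mediated desilylation removes both silyl ethers, and the doubly allylic C8 ether is stable to the basic medium.

Step 11
Reactants: 17 C15 diol
Product: 19 {(E)-3-[(2R,6R,7aR)-6-hydroxy-4,4,7a-trimethyl-2,4,5,6,7,7a-hexahydrobenzofuran-2-yl]but-2-enyl}triphenylphosphonium bromide, via allylic bromide 18 (not isolated)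
Conditions: NBS, Me2S, CH2Cl2, −20 to 0 °C; then PPh3, EtOAc, rt
Reagents that add atoms: N-bromosuccinimide (O=C1CCC(=O)N1Br); triphenylphosphine (c1ccc(cc1)P(c1ccccc1)c1ccccc1)
Why: Corey–Kim bromination is selective for the allylic hydroxyl (the secondary alkoxysulfonium ion reverts on work-up), and SN2 quaternisation of PPh3 by the primary allylic bromide gives the Wittig salt under acid-free conditions that leave C8 untouched.

Step 12
Reactants: 19 C15 phosphonium bromide; 20 (2E,4E,6E)-2,7-dimethylocta-2,4,6-trienedial (3 equiv)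
Product: 22 (3R,5R,8R)-5,8-epoxy-3-hydroxy-5,8-dihydro-12'-apo-β-caroten-12'-al, via allylic ylide 21 (not isolated)
Conditions: NaOMe, CH2Cl2/MeOH, 0 °C to rt; then heptane, 80 °C (Z to E isomerisation)
Reagents that add atoms: none
Why: Wittig olefination of the allylic ylide with an excess of the symmetric dialdehyde should give the mono-adduct, and the hindered 11Z isomer is isomerised thermally to the all-E polyene.

Step 13
Reactants: 22 C25 aldehyde
Product: 23 (3R,5R,8R)-5,8-epoxy-3-hydroxy-5,8-dihydro-10'-apo-β-caroten-10'-al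
Conditions: Ph3P=CHCHO (1.2 equiv), toluene, 80 °C
Reagents that add atoms: (triphenylphosphoranylidene)acetaldehyde (O=CC=P(c1ccccc1)(c1ccccc1)c1ccccc1)
Why: Wittig reaction of the stabilised formylmethylene ylide extends the polyenal by two carbons as the (E)-enal.

Step 14
Reactants: 23 C27 aldehyde
Product: 24 (3R,5R,8R)-5,8-epoxy-3-hydroxy-5,8-dihydro-8'-apo-β-caroten-8'-al (target)
Conditions: Ph3P=C(CH3)CHO (1.5 equiv), toluene, 100 °C
Reagents that add atoms: 2-(triphenylphosphoranylidene)propanal (CC(C=O)=P(c1ccccc1)(c1ccccc1)c1ccccc1)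
Why: Wittig reaction of the stabilised α-methyl formyl ylide gives the trisubstituted (E)-2-methyl enal and completes the C30 chain.

Compound list
1 | (4R,6R)-4-hydroxy-2,2,6-trimethylcyclohexanone (actinol) | O=C1C(C)(C)C[C@H](O)C[C@H]1C | starting material
2 | (4R)-1,4-bis(trimethylsilyloxy)-2,6,6-trimethylcyclohex-1-ene | C[Si](C)(C)OC1=C(C)C[C@@H](O[Si](C)(C)C)CC1(C)C | intermediate
3 | (2R,4S)-2,6,6-trimethyl-2,4-bis(trimethylsilyloxy)cyclohexanone | O=C1C(C)(C)C[C@H](O[Si](C)(C)C)C[C@@]1(C)O[Si](C)(C)C | intermediate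
4 | (2R,4S)-2,4-dihydroxy-2,6,6-trimethylcyclohexanone | O=C1C(C)(C)C[C@H](O)C[C@@]1(C)O | intermediate
5 | (R)-2-hydroxy-2,6,6-trimethylcyclohexane-1,4-dione | O=C1C(C)(C)CC(=O)C[C@@]1(C)O | intermediate
6 | (2R,4R)-2,4-dihydroxy-2,6,6-trimethylcyclohexanone | O=C1C(C)(C)C[C@@H](O)C[C@@]1(C)O | intermediate
7 | (2R,4R)-4-(tert-butyldimethylsilyloxy)-2-hydroxy-2,6,6-trimethylcyclohexanone | O=C1C(C)(C)C[C@@H](O[Si](C)(C)C(C)(C)C)C[C@@]1(C)O | intermediate
8 | 3-methylbut-2-en-1-ol (prenol) | CC(C)=CCO | starting material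
9 | tert-butyldimethyl(3-methylbut-2-enyloxy)silane | CC(C)=CCO[Si](C)(C)C(C)(C)C | intermediate
10 | (E)-4-(tert-butyldimethylsilyloxy)-2-methylbut-2-en-1-ol | OC/C(C)=C/CO[Si](C)(C)C(C)(C)C | intermediate
11 | (E)-(4-bromo-3-methylbut-2-enyloxy)(tert-butyl)dimethylsilane | BrC/C(C)=C/CO[Si](C)(C)C(C)(C)C | intermediate
12 | (2R,4R)-4-(tert-butyldimethylsilyloxy)-2-[(E)-4-(tert-butyldimethylsilyloxy)-2-methylbut-2-enyloxy]-2,6,6-trimethylcyclohexanone | O=C1C(C)(C)C[C@@H](O[Si](C)(C)C(C)(C)C)C[C@@]1(C)OC/C(C)=C/CO[Si](C)(C)C(C)(C)C | intermediate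
13 | lithium alkoxide adduct of 12 (C6 carries O–Li and C(N2)SiMe3; C6 configuration not defined) | [Li+].[O-]C1(C(=[N+]=[N-])[Si](C)(C)C)C(C)(C)C[C@@H](O[Si](C)(C)C(C)(C)C)C[C@@]1(C)OC/C(C)=C/CO[Si](C)(C)C(C)(C)C | intermediate
14 | diazoalkene (C6=C7=N2) derived from 12 | [N-]=[N+]=C=C1C(C)(C)C[C@@H](O[Si](C)(C)C(C)(C)C)C[C@@]1(C)OC/C(C)=C/CO[Si](C)(C)C(C)(C)C | intermediate
15 | exocyclic alkylidene carbene (divalent C7 on C6) | [C]=C1C(C)(C)C[C@@H](O[Si](C)(C)C(C)(C)C)C[C@@]1(C)OC/C(C)=C/CO[Si](C)(C)C(C)(C)C | intermediate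
16 | (2R,6R,7aR)-6-(tert-butyldimethylsilyloxy)-2-[(E)-4-(tert-butyldimethylsilyloxy)but-2-en-2-yl]-4,4,7a-trimethyl-2,4,5,6,7,7a-hexahydrobenzofuran | CC(C)(C)[Si](C)(C)OC/C=C(\C)[C@H]1C=C2C(C)(C)C[C@@H](O[Si](C)(C)C(C)(C)C)C[C@@]2(C)O1 | intermediate
17 | (2R,6R,7aR)-2-[(E)-4-hydroxybut-2-en-2-yl]-4,4,7a-trimethyl-2,4,5,6,7,7a-hexahydrobenzofuran-6-ol | OC/C=C(\C)[C@H]1C=C2C(C)(C)C[C@@H](O)C[C@@]2(C)O1 | intermediate
18 | (2R,6R,7aR)-2-[(E)-4-bromobut-2-en-2-yl]-4,4,7a-trimethyl-2,4,5,6,7,7a-hexahydrobenzofuran-6-ol | BrC/C=C(\C)[C@H]1C=C2C(C)(C)C[C@@H](O)C[C@@]2(C)O1 | intermediate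
19 | {(E)-3-[(2R,6R,7aR)-6-hydroxy-4,4,7a-trimethyl-2,4,5,6,7,7a-hexahydrobenzofuran-2-yl]but-2-enyl}triphenylphosphonium bromide | c1ccccc1[P+](c1ccccc1)(c1ccccc1)C/C=C(\C)[C@H]1C=C2C(C)(C)C[C@@H](O)C[C@@]2(C)O1.[Br-] | intermediate
20 | (2E,4E,6E)-2,7-dimethylocta-2,4,6-trienedial | O=C/C(C)=C/C=C/C=C(\C)C=O | starting material
21 | allylic phosphonium ylide of 19 | c1ccccc1[P+](c1ccccc1)(c1ccccc1)[CH-]/C=C(\C)[C@H]1C=C2C(C)(C)C[C@@H](O)C[C@@]2(C)O1 | intermediate
22 | (3R,5R,8R)-5,8-epoxy-3-hydroxy-5,8-dihydro-12'-apo-β-caroten-12'-al (all-E C25 aldehyde) | O=C/C(C)=C/C=C/C=C(C)/C=C/C=C(\C)[C@H]1C=C2C(C)(C)C[C@@H](O)C[C@@]2(C)O1 | intermediate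
23 | (3R,5R,8R)-5,8-epoxy-3-hydroxy-5,8-dihydro-10'-apo-β-caroten-10'-al (all-E C27 aldehyde) | O=C/C=C/C(C)=C/C=C/C=C(C)/C=C/C=C(\C)[C@H]1C=C2C(C)(C)C[C@@H](O)C[C@@]2(C)O1 | intermediate
24 | (3R,5R,8R)-5,8-epoxy-3-hydroxy-5,8-dihydro-8'-apo-β-caroten-8'-al, i.e. (all-E)-15-[(2R,6R,7aR)-6-hydroxy-4,4,7a-trimethyl-2,4,5,6,7,7a-hexahydrobenzofuran-2-yl]-2,6,11-trimethylhexadeca-2,4,6,8,10,12,14-heptaenal | C\C(C=O)=C/C=C/C(C)=C/C=C/C=C(C)/C=C/C=C(\C)[C@H]1C=C2C(C)(C)C[C@@H](O)C[C@@]2(C)O1 | target

Total step count: 14. Longest linear sequence: 11 steps (steps 1–4 and 8–14); steps 5–7 make the side arm 11.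

Steps most likely to fail

1. Step 9. The carbene may discriminate poorly between the two diastereotopic C8–H bonds, so that the C8 epimer forms beside 16. Fallback, setting out from 12 and coming back at 16: the insertion is run as before, 16 is separated from its C8 epimer F1, and F1 is treated with camphorsulfonic acid (cat.) in CH2Cl2 at 0 °C. Reversible ionisation of the doubly allylic C8–O1 bond and re-closure by the C5 hydroxyl (the known acid epimerisation of furanoid oxides) equilibrates C8, and the mixture is separated again and recycled, replacing kinetic control by thermodynamic recycling.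

2. Step 1. The peracid may attack the enol ether with poor or reversed facial selectivity; the wrong ketol would, after step 2, erode the enantiomeric purity. Fallback, setting out from 1 and coming back at 4, which places the oxygen by nucleophilic epoxidation next to the stereocentre instead: 1 is silylated (tBuMe2SiCl, imidazole) to silyl ether F2; 2-iodoxybenzoic acid in DMSO at 70 °C dehydrogenates it to enone F3; H2O2/NaOH in MeOH adds to C4 anti to the adjacent silyloxy group and gives epoxy ketone F4; LiAlH4 reduces the ketone and opens the epoxide at the secondary C4 to give diol F5; Dess–Martin periodinane oxidises the secondary carbinol to ketol F6; Bu4NF then gives 4.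

3. Step 13. The formyl ylide may react sluggishly with the long polyenal and homologate the product a second time, so conversion is hard to control. Fallback, setting out from 22 and coming back at 24 (bypassing 23 and step 14): Horner–Wadsworth–Emmons reaction of 22 with ethyl (E)-4-(diethoxyphosphoryl)-2-methylbut-2-enoate (CCOC(=O)/C(C)=C/CP(=O)(OCC)OCC; NaH, THF, 0 °C) gives ester F7 in one five-carbon extension; iBu2AlH (CH2Cl2, −78 °C) gives allylic alcohol F8; MnO2 (CH2Cl2, rt) oxidises only the polyenylic alcohol to 24.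

Further compounds
F1 | step 9 | (2S,6R,7aR)-epimer of 16 (C8 epimer) | CC(C)(C)[Si](C)(C)OC/C=C(\C)[C@@H]1C=C2C(C)(C)C[C@@H](O[Si](C)(C)C(C)(C)C)C[C@@]2(C)O1
F2 | step 1 | (4R,6R)-4-(tert-butyldimethylsilyloxy)-2,2,6-trimethylcyclohexanone | O=C1C(C)(C)C[C@H](O[Si](C)(C)C(C)(C)C)C[C@H]1C
F3 | step 1 | (S)-4-(tert-butyldimethylsilyloxy)-2,6,6-trimethylcyclohex-2-en-1-one | O=C1C(C)(C)C[C@H](O[Si](C)(C)C(C)(C)C)C=C1C
F4 | step 1 | 4-(tert-butyldimethylsilyloxy)-2,3-epoxy-2,6,6-trimethylcyclohexanone, epoxide trans to the silyloxy group, C2 as in 4 | O=C1C(C)(C)C[C@H](O[Si](C)(C)C(C)(C)C)[C@H]2O[C@@]12C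
F5 | step 1 | 4-(tert-butyldimethylsilyloxy)-2,6,6-trimethylcyclohexane-1,2-diol, C2 and C4 as in F6, C1 carbinol as epimer mixture | OC1C(C)(C)C[C@H](O[Si](C)(C)C(C)(C)C)C[C@@]1(C)O
F6 | step 1 | (2R,4S)-4-(tert-butyldimethylsilyloxy)-2-hydroxy-2,6,6-trimethylcyclohexanone | O=C1C(C)(C)C[C@H](O[Si](C)(C)C(C)(C)C)C[C@@]1(C)O
F7 | step 13 | ethyl (3R,5R,8R)-5,8-epoxy-3-hydroxy-5,8-dihydro-8'-apo-β-caroten-8'-oate (all-E) | CCOC(=O)/C(C)=C/C=C/C(C)=C/C=C/C=C(C)/C=C/C=C(\C)[C@H]1C=C2C(C)(C)C[C@@H](O)C[C@@]2(C)O1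
F8 | step 13 | (3R,5R,8R)-5,8-epoxy-5,8-dihydro-8'-apo-β-carotene-3,8'-diol (all-E) | OC/C(C)=C/C=C/C(C)=C/C=C/C=C(C)/C=C/C=C(\C)[C@H]1C=C2C(C)(C)C[C@@H](O)C[C@@]2(C)O1
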